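**Strategy.** The pyran ring (ring C: O1, C2, C3, C4, C4a, C8a) is made last, by enlarging a 2,3-dihydrobenzofuran. In the precursor the two vicinal oxygens of ring C are attached the other way round: O1 sits on the future C3 and a free hydroxyl on the benzylic future C2. On ionisation O1 bridges to the benzylic carbon (aryloxiranium ion) and water opens the bridge at the old ring carbon. One operation thus forms the O1–C2 bond, frees the 3-OH and sets the trans (2S,3R) pair. The precursor comes from Shi epoxidation of an (E)-1,3-diarylpropene and 5-exo opening by the ring A phenol; the 7-O-gallate is already in place.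

Key step: step 10

Remark: the target is the 2,3-trans (2S,3R) isomer (gallocatechin type, 7-O-galloyl); 3,4,5-tris(benzyloxy)benzoic acid, its acid chloride and the D-fructose-derived Shi ketone are taken as purchased.

Step 1
Reactants: 1 2,4,6-trihydroxybenzaldehyde
Product: 2 2,4-bis(allyloxy)-6-hydroxybenzaldehyde
Conditions: allyl bromide (2.1 equiv), K2CO3, acetone, reflux
Reagents that add atoms: allyl bromide, C=CCBr
Why: Williamson etherification should take the para hydroxyl and one ortho hydroxyl, while the last hydroxyl is held in a hydrogen bond to the formyl group and stays free.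

Step 2
Reactants: 2 2,4-bis(allyloxy)-6-hydroxybenzaldehyde
Product: 3 2,4-bis(allyloxy)-6-(benzyloxy)benzaldehyde
Conditions: BnBr, K2CO3, DMF, 60 °C
Reagents that add atoms: benzyl bromide, BrCc1ccccc1
Why: Williamson etherification under forcing conditions alkylates the chelated phenol, so the three ring A oxygens are now differentiated (two allyl, one benzyl).

Step 3
Reactants: 4 3,4,5-tris(benzyloxy)benzoic acid
Product: 5 1-[3,4,5-tris(benzyloxy)phenyl]ethan-1-one
Conditions: MeLi (2.2 equiv), THF, 0 °C to 25 °C; aqueous work-up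
Reagents that add atoms: methyllithium, [Li]C
Why: Addition of methyllithium to the lithium carboxylate gives a dilithium gem-diolate that collapses to the methyl ketone only on work-up (carboxylic acid to methyl ketone).

Step 4
Reactants: 3 2,4-bis(allyloxy)-6-(benzyloxy)benzaldehyde; 5 1-[3,4,5-tris(benzyloxy)phenyl]ethan-1-one
Product: 6 (2E)-3-[2,4-bis(allyloxy)-6-(benzyloxy)phenyl]-1-[3,4,5-tris(benzyloxy)phenyl]prop-2-en-1-one
Conditions: KOH, EtOH–THF, 25 °C
Reagents that add atoms: none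
Why: Claisen–Schmidt aldol condensation; elimination of water from the aldolate gives the conjugated E enone with the carbonyl on the ring B side.

Step 5
Reactants: 6 (2E)-3-[2,4-bis(allyloxy)-6-(benzyloxy)phenyl]-1-[3,4,5-tris(benzyloxy)phenyl]prop-2-en-1-one
Product: 7 N'-{(2E)-3-[2,4-bis(allyloxy)-6-(benzyloxy)phenyl]-1-[3,4,5-tris(benzyloxy)phenyl]prop-2-en-1-ylidene}-4-methylbenzenesulfonohydrazide
Conditions: TsNHNH2, AcOH (cat.), EtOH–THF, 50 °C
Reagents that add atoms: p-toluenesulfonyl hydrazide, Cc1ccc(cc1)S(=O)(=O)NN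
Why: Hydrazone condensation at the ketone; the β-carbon is deactivated by the trialkoxyaryl donor, so aza-Michael closure to a pyrazoline should be slow.

Step 6
Reactants: 7 N'-{(2E)-3-[2,4-bis(allyloxy)-6-(benzyloxy)phenyl]-1-[3,4,5-tris(benzyloxy)phenyl]prop-2-en-1-ylidene}-4-methylbenzenesulfonohydrazide
Product: 9 1,5-bis(allyloxy)-3-(benzyloxy)-2-{(2E)-3-[3,4,5-tris(benzyloxy)phenyl]prop-2-en-1-yl}benzene, via allylic diazene 8 (not isolated)
Conditions: catecholborane, CHCl3, 0 °C to 25 °C; then NaOAc·3H2O, reflux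
Reagents that add atoms: none
Why: Reductive 1,3-transposition of an enone tosylhydrazone: hydride adds to the C=N carbon, loss of sulfinate gives diazene 8, and its retro-ene loss of N2 delivers hydrogen to the carbon next to ring A and moves the double bond into conjugation with ring B with E geometry, so the alkene position is fixed by the mechanism.

Step 7
Reactants: 9 1,5-bis(allyloxy)-3-(benzyloxy)-2-{(2E)-3-[3,4,5-tris(benzyloxy)phenyl]prop-2-en-1-yl}benzene
Product: 10 (2R,3R)-2-{[2,4-bis(allyloxy)-6-(benzyloxy)phenyl]methyl}-3-[3,4,5-tris(benzyloxy)phenyl]oxirane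
Conditions: D-fructose-derived Shi ketone (30 mol %), Oxone (2KHSO5·KHSO4·K2SO4), K2CO3, Bu4NHSO4, MeCN–CH2(OMe)2/aq. Na2B4O7 buffer, 0 °C
Reagents that add atoms: potassium peroxymonosulfate (active part of Oxone), [K+].[O-]S(=O)(=O)OO
Why: Shi asymmetric epoxidation: the chiral dioxirane attacks the trans-disubstituted styrene-type alkene through a spiro transition state and should give the (2R,3R)-epoxide, while the two terminal allyl ether alkenes are far less reactive.

Step 8
Reactants: 10 (2R,3R)-2-{[2,4-bis(allyloxy)-6-(benzyloxy)phenyl]methyl}-3-[3,4,5-tris(benzyloxy)phenyl]oxirane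
Product: 12 (R)-[(2S)-4-(benzyloxy)-6-hydroxy-2,3-dihydro-1-benzofuran-2-yl][3,4,5-tris(benzyloxy)phenyl]methanol, via epoxy diphenol 11 (not isolated)
Conditions: Pd(PPh3)4 (5 mol %), K2CO3, MeOH–THF, 25 to 40 °C
Reagents that add atoms: none
Why: Tsuji–Trost-type allyl transfer from both aryl allyl ethers to methoxide (zerovalent palladium) unmasks the phenols, and under these basic, non-ionising conditions the ortho phenoxide opens the epoxide 5-exo-tet at the non-benzylic carbon with inversion, which sets the furan C2 as S and leaves the carbinol centre R.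

Step 9
Reactants: 12 (R)-[(2S)-4-(benzyloxy)-6-hydroxy-2,3-dihydro-1-benzofuran-2-yl][3,4,5-tris(benzyloxy)phenyl]methanol; 13 3,4,5-tris(benzyloxy)benzoyl chloride
Product: 14 (2S)-4-(benzyloxy)-2-{(R)-hydroxy[3,4,5-tris(benzyloxy)phenyl]methyl}-2,3-dihydro-1-benzofuran-6-yl 3,4,5-tris(benzyloxy)benzoate
Conditions: Et3N (1.2 equiv), CH2Cl2, −20 to 0 °C, no acyl-transfer catalyst
Reagents that add atoms: none
Why: Acylation of the phenol by the acid chloride with amine base is much faster than that of the hindered secondary benzylic alcohol, so only the 6-OH (the later 7-O) should be esterified.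

Step 10
Reactants: 14 (2S)-4-(benzyloxy)-2-{(R)-hydroxy[3,4,5-tris(benzyloxy)phenyl]methyl}-2,3-dihydro-1-benzofuran-6-yl 3,4,5-tris(benzyloxy)benzoate
Product: 16 (2S,3R)-5-(benzyloxy)-3-hydroxy-2-[3,4,5-tris(benzyloxy)phenyl]-3,4-dihydro-2H-1-benzopyran-7-yl 3,4,5-tris(benzyloxy)benzoate, via aryloxiranium ion 15 (not isolated)
Conditions: TsOH·H2O (5 mol %), (CF3)2CHOH–H2O (10:1), 25 °C
Reagents that add atoms: water, O
Why: Acid ionises the benzylic carbinol with anchimeric help from the furan oxygen O1, which bridges to the benzylic carbon anti to the leaving water and gives the bicyclic aryloxiranium ion 15; water then opens 15 at the former furan C2 with inversion and breaks the old O1–C bond, so the five-membered ring becomes the chroman. The closest known reaction type is the ring expansion of 2-(1-sulfonyloxyalkyl)tetrahydrofurans to tetrahydropyran-3-ols through bicyclic oxonium ions (oxygen counterpart of the aziridinium-mediated prolinol to piperidin-3-ol expansion), run here as an acid-catalysed hydrolytic version. The only closure is the 3-exo-tet attack of O1 on the benzylic carbon; the six-membered ring then arises by SN2 cleavage of the shared C–O bond and not by a new cyclisation. C2 of the flavan is set by backside entry of O1 (and, if the cation is free, by the preference for the trans-disubstituted oxiranium ion), and C3 by backside entry of water on the centre fixed in step 7, so (R)-carbinol/(2S)-furan should give the (2S,3R)-trans pair. The step needs water to attack the non-benzylic carbon: attack at the benzylic carbon only returns 14 or its epimer, which ionise again, whereas 16 is a non-benzylic secondary alcohol that does not, so the system should funnel to 16. The twisted 4-benzyloxy group and the β-oxygen temper the cation, which favours bridging over hydride shift or proton loss.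

Step 11
Reactants: 16 (2S,3R)-5-(benzyloxy)-3-hydroxy-2-[3,4,5-tris(benzyloxy)phenyl]-3,4-dihydro-2H-1-benzopyran-7-yl 3,4,5-tris(benzyloxy)benzoate
Product: 17 (2S,3R)-3,5-dihydroxy-2-(3,4,5-trihydroxyphenyl)-3,4-dihydro-2H-1-benzopyran-7-yl 3,4,5-trihydroxybenzoate
Conditions: H2 (1 atm), Pd(OH)2/C, THF–MeOH, 25 °C
Reagents that add atoms: none
Why: Hydrogenolysis of the six benzyl ethers; at 1 atm and room temperature the aryl ester and the cyclic benzylic C2–O1 ether should survive and no stereocentre is touched.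

**Compound list**

1 | 2,4,6-trihydroxybenzaldehyde | O=Cc1c(O)cc(O)cc1O | starting material
2 | 2,4-bis(allyloxy)-6-hydroxybenzaldehyde | O=Cc1c(O)cc(OCC=C)cc1OCC=C | intermediate
3 | 2,4-bis(allyloxy)-6-(benzyloxy)benzaldehyde | O=Cc1c(OCC=C)cc(OCC=C)cc1OCc1ccccc1 | intermediate
4 | 3,4,5-tris(benzyloxy)benzoic acid | OC(=O)c1cc(OCc2ccccc2)c(OCc2ccccc2)c(OCc2ccccc2)c1 | starting material
5 | 1-[3,4,5-tris(benzyloxy)phenyl]ethan-1-one | CC(=O)c1cc(OCc2ccccc2)c(OCc2ccccc2)c(OCc2ccccc2)c1 | intermediate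
6 | (2E)-3-[2,4-bis(allyloxy)-6-(benzyloxy)phenyl]-1-[3,4,5-tris(benzyloxy)phenyl]prop-2-en-1-one | O=C(/C=C/c1c(OCC=C)cc(OCC=C)cc1OCc1ccccc1)c1cc(OCc2ccccc2)c(OCc2ccccc2)c(OCc2ccccc2)c1 | intermediate
7 | tosylhydrazone of 6 | Cc1ccc(cc1)S(=O)(=O)NN=C(/C=C/c1c(OCC=C)cc(OCC=C)cc1OCc1ccccc1)c1cc(OCc2ccccc2)c(OCc2ccccc2)c(OCc2ccccc2)c1 | intermediate
8 | {(2E)-3-[2,4-bis(allyloxy)-6-(benzyloxy)phenyl]-1-[3,4,5-tris(benzyloxy)phenyl]prop-2-en-1-yl}diazene (allylic diazene) | N=NC(/C=C/c1c(OCC=C)cc(OCC=C)cc1OCc1ccccc1)c1cc(OCc2ccccc2)c(OCc2ccccc2)c(OCc2ccccc2)c1 | intermediate (not isolated)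
9 | 1,5-bis(allyloxy)-3-(benzyloxy)-2-{(2E)-3-[3,4,5-tris(benzyloxy)phenyl]prop-2-en-1-yl}benzene | C=CCOc1cc(OCC=C)c(C/C=C/c2cc(OCc3ccccc3)c(OCc3ccccc3)c(OCc3ccccc3)c2)c(OCc2ccccc2)c1 | intermediate
10 | (2R,3R)-2-{[2,4-bis(allyloxy)-6-(benzyloxy)phenyl]methyl}-3-[3,4,5-tris(benzyloxy)phenyl]oxirane | C=CCOc1cc(OCC=C)c(C[C@H]2O[C@@H]2c2cc(OCc3ccccc3)c(OCc3ccccc3)c(OCc3ccccc3)c2)c(OCc2ccccc2)c1 | intermediate
11 | 5-(benzyloxy)-4-({(2R,3R)-3-[3,4,5-tris(benzyloxy)phenyl]oxiran-2-yl}methyl)benzene-1,3-diol (epoxy diphenol) | Oc1cc(O)c(C[C@H]2O[C@@H]2c2cc(OCc3ccccc3)c(OCc3ccccc3)c(OCc3ccccc3)c2)c(OCc2ccccc2)c1 | intermediate (not isolated)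
12 | (R)-[(2S)-4-(benzyloxy)-6-hydroxy-2,3-dihydro-1-benzofuran-2-yl][3,4,5-tris(benzyloxy)phenyl]methanol | O[C@H](c1cc(OCc2ccccc2)c(OCc2ccccc2)c(OCc2ccccc2)c1)[C@@H]1Cc2c(OCc3ccccc3)cc(O)cc2O1 | intermediate
13 | 3,4,5-tris(benzyloxy)benzoyl chloride | O=C(Cl)c1cc(OCc2ccccc2)c(OCc2ccccc2)c(OCc2ccccc2)c1 | starting material
14 | (2S)-4-(benzyloxy)-2-{(R)-hydroxy[3,4,5-tris(benzyloxy)phenyl]methyl}-2,3-dihydro-1-benzofuran-6-yl 3,4,5-tris(benzyloxy)benzoate | O[C@H](c1cc(OCc2ccccc2)c(OCc2ccccc2)c(OCc2ccccc2)c1)[C@@H]1Cc2c(OCc3ccccc3)cc(OC(=O)c3cc(OCc4ccccc4)c(OCc4ccccc4)c(OCc4ccccc4)c3)cc2O1 | intermediate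
15 | bridged aryloxiranium ion (O1 bonded to ring A, to the old furan C2 and to the benzylic carbon; aryl and CH2 trans on the three-membered ring) | c1ccccc1COc2cc(cc(OCc3ccccc3)c2OCc4ccccc4)[C@H]5[C@@H]6Cc7c(OCc8ccccc8)cc(OC(=O)c8cc(OCc9ccccc9)c(OCc9ccccc9)c(OCc9ccccc9)c8)cc7[O+]56 | intermediate (not isolated)
16 | (2S,3R)-5-(benzyloxy)-3-hydroxy-2-[3,4,5-tris(benzyloxy)phenyl]-3,4-dihydro-2H-1-benzopyran-7-yl 3,4,5-tris(benzyloxy)benzoate | O=C(Oc1cc(OCc2ccccc2)c2c(c1)O[C@@H](c1cc(OCc3ccccc3)c(OCc3ccccc3)c(OCc3ccccc3)c1)[C@H](O)C2)c1cc(OCc2ccccc2)c(OCc2ccccc2)c(OCc2ccccc2)c1 | intermediate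
17 | (2S,3R)-3,5-dihydroxy-2-(3,4,5-trihydroxyphenyl)-3,4-dihydro-2H-1-benzopyran-7-yl 3,4,5-trihydroxybenzoate | O=C(Oc1cc(O)c2c(c1)O[C@@H](c1cc(O)c(O)c(O)c1)[C@H](O)C2)c1cc(O)c(O)c(O)c1 | target

**Step count and risks**

Total step count: 11. Longest linear sequence: 10 (steps 1, 2, 4 to 11, from 1).

The three steps most likely to fail:

Step 10 (key step). The benzylic cation may leave the bridged ion by 1,2-hydride shift or loss of the neighbouring proton (leading to a ring-opened ketone or an aromatised 2-benzylbenzofuran), or water may add only at the benzylic carbon so that no net change results. Fallback, an acyl relay without strong acid and without water, from 14: (CF3CO)2O and pyridine in CH2Cl2 at −20 °C should give the benzylic trifluoroacetate F1. Warmed in (CF3)2CHOH with 2,6-di-tert-butylpyridine at 40 °C, F1 ionises and the trifluoroacetate should return at the ring carbon of the oxiranium ion under thermodynamic control, giving the flavan-3-yl trifluoroacetate F2. NaHCO3 in MeOH–H2O at 0 °C then removes the trifluoroacetyl group selectively and the route is rejoined at 16.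

Step 8. The epoxide may be lost by methanolysis, or the phenoxide may close at the benzylic carbon in the protic medium, so that regiocontrol of the epoxide opening is lost. Fallback from 9, in which the allyl groups are exchanged for silyl groups before the epoxide is made: Pd(PPh3)4, K2CO3, MeOH on the alkene should give 5-(benzyloxy)-4-{(2E)-3-[3,4,5-tris(benzyloxy)phenyl]prop-2-en-1-yl}benzene-1,3-diol F3. TBSCl and imidazole in DMF give its bis(tert-butyldimethylsilyl) ether F4. Shi epoxidation as in step 7 gives the (2R,3R)-epoxide of the bis-silyl ether F5. Bu4NF in THF at 0 °C then removes both silyl groups, and the naked ortho phenoxide should close 5-exo in the aprotic medium; the route is rejoined at 12.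

Step 6. Hydride may be delivered in a conjugate sense or incompletely to the unsaturated tosylhydrazone, or 7 may cyclise to a pyrazoline, so that the alkene is not transposed cleanly. Fallback from 6 by stepwise saturation, reduction and dehydration: conjugate reduction with [(Ph3P)CuH]6 in toluene (allyl and benzyl ethers untouched) should give 3-[2,4-bis(allyloxy)-6-(benzyloxy)phenyl]-1-[3,4,5-tris(benzyloxy)phenyl]propan-1-one F6. NaBH4 in MeOH–THF gives 3-[2,4-bis(allyloxy)-6-(benzyloxy)phenyl]-1-[3,4,5-tris(benzyloxy)phenyl]propan-1-ol F7. Burgess dehydration in toluene at 60 °C (syn elimination toward the only neighbouring CH2) should give the E alkene; the route is rejoined at 9 and bypasses 7 and 8.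

**Further compounds**

F1 | step 10 | (R)-[(2S)-4-(benzyloxy)-6-{[3,4,5-tris(benzyloxy)benzoyl]oxy}-2,3-dihydro-1-benzofuran-2-yl][3,4,5-tris(benzyloxy)phenyl]methyl trifluoroacetate | O=C(O[C@H](c1cc(OCc2ccccc2)c(OCc2ccccc2)c(OCc2ccccc2)c1)[C@@H]1Cc2c(OCc3ccccc3)cc(OC(=O)c3cc(OCc4ccccc4)c(OCc4ccccc4)c(OCc4ccccc4)c3)cc2O1)C(F)(F)F
F2 | step 10 | (2S,3R)-5-(benzyloxy)-3-[(trifluoroacetyl)oxy]-2-[3,4,5-tris(benzyloxy)phenyl]-3,4-dihydro-2H-1-benzopyran-7-yl 3,4,5-tris(benzyloxy)benzoate | O=C(Oc1cc(OCc2ccccc2)c2c(c1)O[C@@H](c1cc(OCc3ccccc3)c(OCc3ccccc3)c(OCc3ccccc3)c1)[C@H](OC(=O)C(F)(F)F)C2)c1cc(OCc2ccccc2)c(OCc2ccccc2)c(OCc2ccccc2)c1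
F3 | step 8 | 5-(benzyloxy)-4-{(2E)-3-[3,4,5-tris(benzyloxy)phenyl]prop-2-en-1-yl}benzene-1,3-diol | Oc1cc(O)c(C/C=C/c2cc(OCc3ccccc3)c(OCc3ccccc3)c(OCc3ccccc3)c2)c(OCc2ccccc2)c1
F4 | step 8 | 1-(benzyloxy)-3,5-bis[(tert-butyldimethylsilyl)oxy]-2-{(2E)-3-[3,4,5-tris(benzyloxy)phenyl]prop-2-en-1-yl}benzene | CC(C)(C)[Si](C)(C)Oc1cc(O[Si](C)(C)C(C)(C)C)c(C/C=C/c2cc(OCc3ccccc3)c(OCc3ccccc3)c(OCc3ccccc3)c2)c(OCc2ccccc2)c1
F5 | step 8 | (2R,3R)-2-({2-(benzyloxy)-4,6-bis[(tert-butyldimethylsilyl)oxy]phenyl}methyl)-3-[3,4,5-tris(benzyloxy)phenyl]oxirane | CC(C)(C)[Si](C)(C)Oc1cc(O[Si](C)(C)C(C)(C)C)c(C[C@H]2O[C@@H]2c2cc(OCc3ccccc3)c(OCc3ccccc3)c(OCc3ccccc3)c2)c(OCc2ccccc2)c1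
F6 | step 6 | 3-[2,4-bis(allyloxy)-6-(benzyloxy)phenyl]-1-[3,4,5-tris(benzyloxy)phenyl]propan-1-one | O=C(CCc1c(OCC=C)cc(OCC=C)cc1OCc1ccccc1)c1cc(OCc2ccccc2)c(OCc2ccccc2)c(OCc2ccccc2)c1
F7 | step 6 | 3-[2,4-bis(allyloxy)-6-(benzyloxy)phenyl]-1-[3,4,5-tris(benzyloxy)phenyl]propan-1-ol | OC(CCc1c(OCC=C)cc(OCC=C)cc1OCc1ccccc1)c1cc(OCc2ccccc2)c(OCc2ccccc2)c(OCc2ccccc2)c1
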